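**Retrosynthetic overview**
- Target ⇐ Tsuji–Wacker oxidation of a terminal alkene (side-chain ketone) ⇐ Stiles carboxylation / Mannich methylenation of a cis-paraconic acid that carries a pentadec-14-enyl chain.
- cis-γ-Lactone acid ⇐ invertive ring expansion of a cis-β-lactone (oxetan-2-one → oxolan-2-one) by its own tert-butyl ester arm. This is the key step: it builds the five-membered ring and turns C4 (R) of the small ring into C2 (S) of the large one.
- cis-β-Lactone ⇐ catalytic asymmetric ketene–aldehyde cyclocondensation of hexadec-15-enal with the ketene from mono-tert-butyl succinate (succinic anhydride + t-BuOH).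
- Hexadec-15-enal (C16) ⇐ C13 Grignard + acrolein dimethyl acetal (C3, SN2′) ⇐ hept-6-enyl Grignard (C7) + 1,6-dibromohexane (C6).
- Ring order: the four-membered lactone first (step 4), then the γ-lactone by ring expansion (step 5); no other ring is made.

Assumption: O-trimethylsilylquinidine is taken to give the (3S,4R)-β-lactone, by analogy with the known sense of cinchona-catalysed ketene–aldehyde cycloadditions; if the sense is opposite, O-trimethylsilylquinine is used and nothing else changes. Lactones are numbered as oxolanes: O1, C2 (chain), C3 (CO2H), C4, C5 (C=O).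

**Step 1**
Reactants: 1 7-bromohept-1-ene; 2 1,6-dibromohexane
Product: 4 13-bromotridec-1-ene, via hept-6-en-1-ylmagnesium bromide 3 (not isolated)
Conditions: Mg, THF, rt; then added to 2 (3 equiv), Li2CuCl4 (3 mol%), THF, −10 → 0 °C
Reagents that add atoms: none
Why: Kochi-type Li2CuCl4-catalysed sp3–sp3 coupling of a primary Grignard reagent with a primary bromide, the excess of dibromide favouring mono-coupling (no stereocenter; the hept-6-enyl radical cyclises too slowly to matter during Grignard formation).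

**Step 2**
Reactants: 4 13-bromotridec-1-ene; 5 3,3-dimethoxyprop-1-ene (acrolein dimethyl acetal)
Product: 8 hexadec-15-enal, via tridec-12-en-1-ylmagnesium bromide 6 (not isolated), via enol ether 7 (not isolated)
Conditions: Mg, THF, 40 °C; then 5, CuBr (5 mol%), THF, −10 °C → rt; then 1 M HCl, THF, rt
Reagents that add atoms: water, O
Why: CuBr-catalysed SN2′ substitution of the allylic acetal by the Grignard reagent gives the enol ether, which aqueous acid hydrolyses to the aldehyde three carbons longer (the acetal acts as a 3-oxopropyl cation equivalent).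

**Step 3**
Reactants: 9 succinic anhydride
Product: 10 4-(tert-butoxy)-4-oxobutanoic acid
Conditions: t-BuOH (3 equiv), N-hydroxysuccinimide (0.3 equiv), DMAP (0.1 equiv), Et3N (0.3 equiv), toluene, reflux
Reagents that add atoms: tert-butanol, CC(C)(C)O
Why: DMAP/N-hydroxysuccinimide-catalysed alcoholysis of the cyclic anhydride gives the mono-tert-butyl ester (ring-opening esterification).

**Step 4**
Reactants: 10 4-(tert-butoxy)-4-oxobutanoic acid; 8 hexadec-15-enal
Product: 13 tert-butyl 2-[(3S,4R)-2-oxo-4-(pentadec-14-en-1-yl)oxetan-3-yl]acetate (cis), via acid chloride 11 (not isolated), via ketene 12 (not isolated)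
Conditions: (COCl)2, DMF (cat.), CH2Cl2, 0 °C, evaporate cold; then slow addition to 8, O-trimethylsilylquinidine (10 mol%), LiClO4 (2 equiv), i-Pr2NEt (2.5 equiv), CH2Cl2/Et2O, −78 °C
Reagents that add atoms: none
Why: Cinchona alkaloid/LiClO4-catalysed acyl halide–aldehyde cyclocondensation (formal ketene–aldehyde [2+2] through a chiral acylammonium enolate, aldol addition then lactonisation), in which the Li-bridged closed transition state gives the cis lactone and the quinidine-derived catalyst shields one enolate face, so C3 (S) and C4 (R) are set together.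

**Step 5**
Reactants: 13 tert-butyl 2-[(3S,4R)-2-oxo-4-(pentadec-14-en-1-yl)oxetan-3-yl]acetate
Product: 15 (2S,3S)-5-oxo-2-(pentadec-14-en-1-yl)oxolane-3-carboxylic acid (cis), via trimethylsilyl ester 14 (not isolated)
Conditions: Me3SiOTf (1.3 equiv), 2,6-di-tert-butyl-4-methylpyridine (1.5 equiv), CH2Cl2, −78 → 0 °C; then aq. citric acid
Reagents that add atoms: none
Why: Proposed new method: O-silylation of the β-lactone carbonyl by Me3SiOTf makes the ring carboxylate a leaving group on C4, so the carbonyl oxygen of the tert-butyl ester on the cis C3 arm attacks C4 from the back in a 5-exo-tet SN2 step (inversion, 4R of the oxetanone becomes 2S of the oxolane) while the untouched C3 centre becomes C3 (S) of the oxolane and the resulting 2-tert-butoxyoxolan-2-ylium ion sheds isobutene, giving a strain-driven, stereospecific ring expansion of an oxetan-2-one to an oxolan-2-one; the closest known reaction type is the Lewis-acid-promoted intramolecular SN2 opening of β-lactones by a pendant ether or ketone oxygen (ring expansion to tetrahydrofurans with inversion at C4), combined with dealkylative lactonisation of tert-butyl esters onto activated carbon electrophiles.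

**Step 6**
Reactants: 15 (2S,3S)-5-oxo-2-(pentadec-14-en-1-yl)oxolane-3-carboxylic acid
Product: 17 (2S,3S)-4-methylidene-5-oxo-2-(pentadec-14-en-1-yl)oxolane-3-carboxylic acid, via lactone dicarboxylic acid 16 (not isolated)
Conditions: MeOMgOCO2Me (methyl magnesium carbonate, 2 M in DMF, 35 equiv), 130 °C; cold 2 M HCl work-up; then 37% aq. CH2O, N-methylaniline, NaOAc, AcOH, rt
Reagents that add atoms: formaldehyde, C=O
Why: Stiles carboxylation at C4 (α to the lactone carbonyl) followed by decarboxylative Mannich methylenation, in which the magnesium carboxylate at C3 blocks deprotonation there, so the cis C2/C3 relationship is kept.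

**Step 7**
Reactants: 17 (2S,3S)-4-methylidene-5-oxo-2-(pentadec-14-en-1-yl)oxolane-3-carboxylic acid
Product: 18 allo-pertusaric acid, (2S,3S)-4-methylidene-5-oxo-2-(14-oxopentadecyl)oxolane-3-carboxylic acid
Conditions: PdCl2 (10 mol%), CuCl (1 equiv), O2 (1 atm), DMF/H2O 7:1, rt
Reagents that add atoms: water, O
Why: Tsuji–Wacker oxidation, in which Markovnikov hydroxypalladation of the mono-substituted terminal alkene gives the methyl ketone while the electron-poor 1,1-disubstituted methylene lactone is not attacked and no stereocenter is touched.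

**Compound list**
1 | 7-bromohept-1-ene | C=CCCCCCBr | starting material
2 | 1,6-dibromohexane | BrCCCCCCBr | starting material
3 | hept-6-en-1-ylmagnesium bromide | C=CCCCCC[Mg]Br | intermediate
4 | 13-bromotridec-1-ene | C=CCCCCCCCCCCCBr | intermediate
5 | 3,3-dimethoxyprop-1-ene | C=CC(OC)OC | starting material
6 | tridec-12-en-1-ylmagnesium bromide | C=CCCCCCCCCCCC[Mg]Br | intermediate
7 | (1Z)-1-methoxyhexadeca-1,15-diene (Z mainly) | CO/C=C\CCCCCCCCCCCCC=C | intermediate
8 | hexadec-15-enal | C=CCCCCCCCCCCCCCC=O | intermediate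
9 | succinic anhydride | O=C1CCC(=O)O1 | starting material
10 | 4-(tert-butoxy)-4-oxobutanoic acid | CC(C)(C)OC(=O)CCC(=O)O | intermediate
11 | tert-butyl 4-chloro-4-oxobutanoate | CC(C)(C)OC(=O)CCC(=O)Cl | intermediate
12 | tert-butyl 4-oxobut-3-enoate (ketene) | CC(C)(C)OC(=O)CC=C=O | intermediate
13 | tert-butyl 2-[(3S,4R)-2-oxo-4-(pentadec-14-en-1-yl)oxetan-3-yl]acetate | O=C1O[C@H](CCCCCCCCCCCCCC=C)[C@@H]1CC(=O)OC(C)(C)C | intermediate
14 | trimethylsilyl (2S,3S)-5-oxo-2-(pentadec-14-en-1-yl)oxolane-3-carboxylate | C1C(=O)O[C@@H](CCCCCCCCCCCCCC=C)[C@H]1C(=O)O[Si](C)(C)C | intermediate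
15 | (2S,3S)-5-oxo-2-(pentadec-14-en-1-yl)oxolane-3-carboxylic acid | C1C(=O)O[C@@H](CCCCCCCCCCCCCC=C)[C@H]1C(=O)O | intermediate
16 | (2S,3S)-5-oxo-2-(pentadec-14-en-1-yl)oxolane-3,4-dicarboxylic acid (C4 epimers) | OC(=O)C1C(=O)O[C@@H](CCCCCCCCCCCCCC=C)[C@H]1C(=O)O | intermediate
17 | (2S,3S)-4-methylidene-5-oxo-2-(pentadec-14-en-1-yl)oxolane-3-carboxylic acid | C=C1C(=O)O[C@@H](CCCCCCCCCCCCCC=C)[C@H]1C(=O)O | intermediate
18 | allo-pertusaric acid, (2S,3S)-4-methylidene-5-oxo-2-(14-oxopentadecyl)oxolane-3-carboxylic acid | C=C1C(=O)O[C@@H](CCCCCCCCCCCCCC(C)=O)[C@H]1C(=O)O | target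

**Totals**
Total step count: 7. Longest linear sequence: 6 steps (1, 2, 4, 5, 6, 7); step 3 is a one-step side branch.

**Three steps most likely to fail**

Step 5 (the new ring expansion). The ester oxygen could instead attack the acyl carbon; that anhydride pathway would keep the carbinol configuration and give the trans lactone. Elimination to the alkylidene succinate is the other risk. The fallback uses known chemistry, sets out from 13 and comes back at 15. Methanolysis of 13 (K2CO3, MeOH, 0 °C; acyl–oxygen cleavage, retention) gives 4-tert-butyl 1-methyl (2S)-2-[(1R)-1-hydroxyhexadec-15-en-1-yl]butanedioate F1. MsCl, Et3N, CH2Cl2, −20 °C gives 4-tert-butyl 1-methyl (2S)-2-[(1R)-1-(methanesulfonyloxy)hexadec-15-en-1-yl]butanedioate F2. CF3CO2H in CH2Cl2 removes the tert-butyl group to give (3S,4R)-4-(methanesulfonyloxy)-3-(methoxycarbonyl)nonadec-18-enoic acid F3. Its carboxylate (NaHCO3, DMF, 40 °C) displaces the mesylate with inversion to give methyl (2S,3S)-5-oxo-2-(pentadec-14-en-1-yl)oxolane-3-carboxylate F4. Me3SnOH in 1,2-dichloroethane at 80 °C cleaves the methyl ester to 15.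

Step 4 (cyclocondensation). The acid chloride 11 may cyclise to succinic anhydride with loss of the tert-butyl group, and the cis ratio or ee may be low with this functionalised ketene. The fallback sets out from 10 (with 8) and comes back at 13. DCC/DMAP coupling of 10 with (S)-4-benzyl-1,3-oxazolidin-2-one gives tert-butyl 4-[(4S)-4-benzyl-2-oxo-1,3-oxazolidin-3-yl]-4-oxobutanoate F5. Bu2BOTf, i-Pr2NEt, CH2Cl2, −78 °C, then 8 (syn aldol through the Z boron enolate and a Zimmerman–Traxler transition state) gives tert-butyl (3S,4R)-3-[(4S)-4-benzyl-2-oxo-1,3-oxazolidine-3-carbonyl]-4-hydroxynonadec-18-enoate F6. LiOH/H2O2 in THF/H2O at 0 °C removes the auxiliary to give (2S,3R)-2-[2-(tert-butoxy)-2-oxoethyl]-3-hydroxyoctadec-17-enoic acid F7. PhSO2Cl in pyridine at 0 °C closes the β-lactone through carboxyl activation, with retention, to 13.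

Step 7 (Wacker oxidation on the finished methylene lactone). Palladium hydride species could move the exocyclic double bond into the ring and erase C3, or the free acid could interfere. The fallback sets out from 15 and comes back at 18; it installs the ketone before the methylene group exists. The same PdCl2/CuCl/O2 oxidation on 15 gives (2S,3S)-5-oxo-2-(14-oxopentadecyl)oxolane-3-carboxylic acid F8. 1,2-Bis(trimethylsilyloxy)ethane with Me3SiOTf (cat.) in CH2Cl2 at −78 °C, then aqueous work-up, gives (2S,3S)-2-[13-(2-methyl-1,3-dioxolan-2-yl)tridecyl]-5-oxooxolane-3-carboxylic acid F9; the ketal is needed because MeOMgOCO2Me would also carboxylate a free methyl ketone. MeOMgOCO2Me in DMF at 130 °C with a cold citric acid work-up gives (2S,3S)-2-[13-(2-methyl-1,3-dioxolan-2-yl)tridecyl]-5-oxooxolane-3,4-dicarboxylic acid F10. CH2O, N-methylaniline, NaOAc, AcOH gives (2S,3S)-4-methylidene-2-[13-(2-methyl-1,3-dioxolan-2-yl)tridecyl]-5-oxooxolane-3-carboxylic acid F11. Pyridinium p-toluenesulfonate in wet acetone at rt frees the ketone to give 18.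

**Further compounds**
F1 | step 5 | 4-tert-butyl 1-methyl (2S)-2-[(1R)-1-hydroxyhexadec-15-en-1-yl]butanedioate | COC(=O)[C@@H](CC(=O)OC(C)(C)C)[C@H](O)CCCCCCCCCCCCCC=C
F2 | step 5 | 4-tert-butyl 1-methyl (2S)-2-[(1R)-1-(methanesulfonyloxy)hexadec-15-en-1-yl]butanedioate | COC(=O)[C@@H](CC(=O)OC(C)(C)C)[C@H](OS(C)(=O)=O)CCCCCCCCCCCCCC=C
F3 | step 5 | (3S,4R)-4-(methanesulfonyloxy)-3-(methoxycarbonyl)nonadec-18-enoic acid | COC(=O)[C@@H](CC(=O)O)[C@H](OS(C)(=O)=O)CCCCCCCCCCCCCC=C
F4 | step 5 | methyl (2S,3S)-5-oxo-2-(pentadec-14-en-1-yl)oxolane-3-carboxylate | C1C(=O)O[C@@H](CCCCCCCCCCCCCC=C)[C@H]1C(=O)OC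
F5 | step 4 | tert-butyl 4-[(4S)-4-benzyl-2-oxo-1,3-oxazolidin-3-yl]-4-oxobutanoate | CC(C)(C)OC(=O)CCC(=O)N1[C@@H](Cc2ccccc2)COC1=O
F6 | step 4 | tert-butyl (3S,4R)-3-[(4S)-4-benzyl-2-oxo-1,3-oxazolidine-3-carbonyl]-4-hydroxynonadec-18-enoate | CC(C)(C)OC(=O)C[C@H](C(=O)N1[C@@H](Cc2ccccc2)COC1=O)[C@H](O)CCCCCCCCCCCCCC=C
F7 | step 4 | (2S,3R)-2-[2-(tert-butoxy)-2-oxoethyl]-3-hydroxyoctadec-17-enoic acid | OC(=O)[C@@H](CC(=O)OC(C)(C)C)[C@H](O)CCCCCCCCCCCCCC=C
F8 | step 7 | (2S,3S)-5-oxo-2-(14-oxopentadecyl)oxolane-3-carboxylic acid | C1C(=O)O[C@@H](CCCCCCCCCCCCCC(C)=O)[C@H]1C(=O)O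
F9 | step 7 | (2S,3S)-2-[13-(2-methyl-1,3-dioxolan-2-yl)tridecyl]-5-oxooxolane-3-carboxylic acid | C1C(=O)O[C@@H](CCCCCCCCCCCCCC2(C)OCCO2)[C@H]1C(=O)O
F10 | step 7 | (2S,3S)-2-[13-(2-methyl-1,3-dioxolan-2-yl)tridecyl]-5-oxooxolane-3,4-dicarboxylic acid (C4 epimers) | OC(=O)C1C(=O)O[C@@H](CCCCCCCCCCCCCC2(C)OCCO2)[C@H]1C(=O)O
F11 | step 7 | (2S,3S)-4-methylidene-2-[13-(2-methyl-1,3-dioxolan-2-yl)tridecyl]-5-oxooxolane-3-carboxylic acid | C=C1C(=O)O[C@@H](CCCCCCCCCCCCCC2(C)OCCO2)[C@H]1C(=O)O
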